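**Retrosynthetic overview**
- Feature: the only ring is a 3,6-dihydro-2H-pyran (O1, C2, C3, C4=C5, C6). Its O1–C2 bond links the C6 allylic oxygen to C2, the sole stereocentre, which carries the 2-propenoate unit, so C2 is the carbinol carbon of a Morita–Baylis–Hillman adduct.
- O1–C2 (the one ring closure, second-last step): acid ⇒ methyl ester ⇒ racemic tert-butyl carbonate bearing a free (Z)-allylic CH2OH. A chiral tertiary amine closes it by two successive SN2′ steps that erase and then rewrite C2.
- C2–Cα: the carbinol comes from a β,γ-unsaturated aldehyde and an α-(methoxycarbonyl)vinylaluminium reagent made from methyl propiolate. The slow amine-catalysed acrylate coupling is avoided because it would move the alkene of this aldehyde into conjugation.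
- C4=C5: Z-selective Wittig reaction of a 3-silyloxypropyl ylide with an α-silyloxy ketone. The ketone is built from (2E,6E)-farnesyl bromide and the dimethylhydrazone of O-TBDPS hydroxyacetone, and TBS versus TBDPS distinguishes the two primary alcohols.

Key step: step 11

Assumption: the sense of induction of the cinchona catalyst in this ring closure cannot be predicted with confidence. The route is written with (DHQD)2PHAL, and the pseudoenantiomer (DHQ)2PHAL replaces it if a test run shows (R)-C2. Pyran numbering (O1, C2 to C6) is used in all discussion.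

**Step 1**
Reactants: 1 hydroxyacetone
Product: 2 1-(tert-butyldiphenylsilyloxy)propan-2-one
Conditions: TBDPSCl, imidazole, CH2Cl2, 0 °C → rt
Reagents that add atoms: tert-butyldiphenylsilyl chloride, CC(C)(C)[Si](Cl)(c1ccccc1)c1ccccc1
Why: Imidazole-promoted silyl ether formation on the primary alcohol installs a bulky, acid-stable group that should survive the TBS cleavage of step 6 and shield the OCH2 position in step 3.

**Step 2**
Reactants: 2 1-(tert-butyldiphenylsilyloxy)propan-2-one
Product: 3 1-(tert-butyldiphenylsilyloxy)propan-2-one N,N-dimethylhydrazone (C=N isomers)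
Conditions: Me2NNH2, MgSO4, CH2Cl2, rt
Reagents that add atoms: N,N-dimethylhydrazine, CN(C)N
Why: Hydrazone condensation turns the electrophilic ketone into a form that does not self-condense and can be metalated regioselectively.

**Step 3**
Reactants: 3 hydrazone; 4 (2E,6E)-farnesyl bromide
Product: 7 (5E,9E)-1-(tert-butyldiphenylsilyloxy)-6,10,14-trimethylpentadeca-5,9,13-trien-2-one, via lithiated hydrazone 5 (not isolated), via alkylated hydrazone 6 (not isolated)
Conditions: LiN(iPr)2, THF, −78 → 0 °C; 4, −78 → 0 °C; then sat. aq. oxalic acid, Et2O, rt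
Reagents that add atoms: water, O
Why: In this dimethylhydrazone (azaenolate) alkylation, kinetic deprotonation should take the open CH3 rather than the OCH2 beside the TBDPS group, the azaenolate displaces the primary allylic bromide by SN2 without disturbing the E-alkenes, and biphasic oxalic acid hydrolyses the C=N bond while sparing silyl ether and triene.

**Step 4**
Reactants: 8 (3-bromopropoxy)(tert-butyl)dimethylsilane
Product: 9 [3-(tert-butyldimethylsilyloxy)propyl]triphenylphosphonium bromide
Conditions: PPh3, MeCN, reflux
Reagents that add atoms: triphenylphosphine, c1ccc(cc1)P(c1ccccc1)c1ccccc1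
Why: SN2 quaternisation of triphenylphosphine by an unhindered primary bromide gives the phosphonium salt, and the γ-silyloxy group is not a leaving group under these conditions.

**Step 5**
Reactants: 9 phosphonium bromide; 7 ketone
Product: 11 (3Z,7E,11E)-1-(tert-butyldimethylsilyloxy)-4-[(tert-butyldiphenylsilyloxy)methyl]-8,12,16-trimethylheptadeca-3,7,11,15-tetraene, via phosphorus ylide 10 (not isolated)
Conditions: KN(SiMe3)2, THF, −78 → 0 °C; then 7, −78 °C → rt
Reagents that add atoms: none
Why: In the Wittig olefination under lithium-free kinetic conditions, non-stabilised ylides and α-oxygenated ketones are known to give the trisubstituted alkene with the ylide chain cis to the CH2O group, which is the (Z)-geometry that later places C3 and C6 on one side; any (E)-isomer is removed by chromatography here or at 12.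

**Step 6**
Reactants: 11 bis-silyl ether
Product: 12 (3Z,7E,11E)-4-[(tert-butyldiphenylsilyloxy)methyl]-8,12,16-trimethylheptadeca-3,7,11,15-tetraen-1-ol
Conditions: CSA (cat.), MeOH/CH2Cl2, 0 °C
Reagents that add atoms: none
Why: Acid-catalysed methanolysis of silyl ethers is governed by bulk at silicon, so the primary TBS ether should cleave well before the TBDPS ether, and the mild acid leaves the trisubstituted alkenes alone.

**Step 7**
Reactants: 12 homoallylic alcohol
Product: 13 (3Z,7E,11E)-4-[(tert-butyldiphenylsilyloxy)methyl]-8,12,16-trimethylheptadeca-3,7,11,15-tetraenal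
Conditions: Dess–Martin periodinane, NaHCO3, CH2Cl2, 0 °C; crude 13 used at once
Reagents that add atoms: none
Why: The buffered Dess–Martin oxidation is neutral and fast, stops at the aldehyde and avoids the amine base that would shift the β,γ-alkene into conjugation.

**Step 8**
Reactants: 13 aldehyde; 14 methyl propiolate
Product: 16 racemic methyl (5Z,9E,13E)-6-[(tert-butyldiphenylsilyloxy)methyl]-3-hydroxy-10,14,18-trimethyl-2-methylenenonadeca-5,9,13,17-tetraenoate, via vinylalane 15 (not isolated)
Conditions: iBu2AlH, HMPA, THF, 0 °C; 14, 0 °C; then 13, 0 °C → rt; aq. potassium sodium tartrate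
Reagents that add atoms: none
Why: In this vinylalumination, 1,4-hydroalumination of the propiolate gives the α-(methoxycarbonyl)vinylalane 15, which adds 1,2 to the aldehyde and delivers the Morita–Baylis–Hillman carbinol without an amine and without a long reaction time; the new centre forms racemic, which does not matter because step 11 erases it.

**Step 9**
Reactants: 16 carbinol
Product: 17 methyl (5Z,9E,13E)-3-(tert-butoxycarbonyloxy)-6-[(tert-butyldiphenylsilyloxy)methyl]-10,14,18-trimethyl-2-methylenenonadeca-5,9,13,17-tetraenoate (racemic at C3 of the chain)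
Conditions: Boc2O, DMAP (cat.), CH2Cl2, 0 °C → rt
Reagents that add atoms: di-tert-butyl dicarbonate, CC(C)(C)OC(=O)OC(=O)OC(C)(C)C
Why: DMAP-catalysed O-acylation is the standard way to make Morita–Baylis–Hillman tert-butyl carbonates, and the only free hydroxyl in 16 is the one to be activated.

**Step 10**
Reactants: 17 silyl carbonate
Product: 18 methyl (5Z,9E,13E)-3-(tert-butoxycarbonyloxy)-6-(hydroxymethyl)-10,14,18-trimethyl-2-methylenenonadeca-5,9,13,17-tetraenoate (racemic at C3 of the chain)
Conditions: Bu4NF, AcOH, THF, 0 °C → rt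
Reagents that add atoms: none
Why: Fluoride-induced desilylation buffered with acetic acid frees the allylic alcohol without building up alkoxide, so carbonate, acrylate and methyl ester should stay intact.

**Step 11**
Reactants: 18 hydroxy carbonate
Product: 20 methyl 2-[(2S)-5-[(3E,7E)-4,8,12-trimethyltrideca-3,7,11-trien-1-yl]-3,6-dihydro-2H-pyran-2-yl]prop-2-enoate, via allylammonium alkoxide 19 (not isolated)
Conditions: (DHQD)2PHAL (hydroquinidine 1,4-phthalazinediyl diether, 20 mol %), 4 Å MS, toluene (0.01 M), rt → 40 °C
Reagents that add atoms: none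
Why: Proposed new method: the quinuclidine nitrogen of the catalyst adds SN2′ to the acrylate CH2 of either enantiomer of 18, the tert-butyl carbonate leaves and falls apart to CO2 and tert-butoxide, and this base takes the proton of the C6 hydroxyl, giving allylammonium alkoxide 19 in which the former carbinol carbon is trigonal. The alkoxide then attacks that carbon (C2) in a second SN2′ step that makes O1–C2, releases the amine and restores the exo-methylene ester; the closest known reaction type is the intermolecular cinchona-amine-catalysed allylic substitution of Morita–Baylis–Hillman carbonates by oxygen nucleophiles such as phenols, water, hydroperoxides and alcohols, which has not been shown as a ring closure by a tethered aliphatic alcohol on an alkyl-substituted carbonate. The pyran closes in the 6-exo-trig mode onto the C2=Cα bond of 19, helped by the (Z)-C4=C5 alkene, which already holds C3 and C6 on the same side. C2 is the only new stereocentre and is controlled by the catalyst, whose alkaloid ether wall leaves one face of the ammonium enoate open, so the racemic centre of 18 has no say as long as both enantiomers are carried to full conversion. Regioselectivity for C2 over the CH2N terminus is secured by ring size (six against eight atoms), and ring closure is favoured over intermolecular etherification by high dilution. The selectivity that remains to be won is substitution over loss of a doubly allylic C3 proton from 19 (1,4-elimination of the amine to a conjugated triene ester), which is why an apolar solvent, dry conditions and the lowest workable temperature are specified.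

**Step 12**
Reactants: 20 methyl ester
Product: 22 2-[(2S)-5-[(3E,7E)-4,8,12-trimethyltrideca-3,7,11-trien-1-yl]-3,6-dihydro-2H-pyran-2-yl]prop-2-enoic acid, via lithium carboxylate 21 (not isolated)
Conditions: LiOH, THF/MeOH/H2O, 0 °C → rt; then 1 M HCl to pH 3, 0 °C
Reagents that add atoms: lithium hydroxide, [Li+].[OH-]
Why: Saponification by acyl–oxygen cleavage removes the methyl ester, and C2–H sits on a carbon that is only cross-conjugated with the carboxyl group, so it is not acidified and the stereocentre should not epimerise.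

**Compound list**
1 | hydroxyacetone | CC(=O)CO | starting material
2 | 1-(tert-butyldiphenylsilyloxy)propan-2-one | CC(=O)CO[Si](c1ccccc1)(c1ccccc1)C(C)(C)C | intermediate
3 | 1-(tert-butyldiphenylsilyloxy)propan-2-one N,N-dimethylhydrazone | CC(CO[Si](c1ccccc1)(c1ccccc1)C(C)(C)C)=NN(C)C | intermediate
4 | (2E,6E)-farnesyl bromide | BrC/C=C(\C)CC/C=C(\C)CCC=C(C)C | starting material
5 | lithiated hydrazone (azaenolate, drawn C-lithiated at the former CH3) | [Li]CC(CO[Si](c1ccccc1)(c1ccccc1)C(C)(C)C)=NN(C)C | intermediate
6 | N,N-dimethylhydrazone of ketone 7 | CN(C)N=C(CO[Si](c1ccccc1)(c1ccccc1)C(C)(C)C)CC/C=C(\C)CC/C=C(\C)CCC=C(C)C | intermediate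
7 | (5E,9E)-1-(tert-butyldiphenylsilyloxy)-6,10,14-trimethylpentadeca-5,9,13-trien-2-one | O=C(CO[Si](c1ccccc1)(c1ccccc1)C(C)(C)C)CC/C=C(\C)CC/C=C(\C)CCC=C(C)C | intermediate
8 | (3-bromopropoxy)(tert-butyl)dimethylsilane | BrCCCO[Si](C)(C)C(C)(C)C | starting material
9 | [3-(tert-butyldimethylsilyloxy)propyl]triphenylphosphonium bromide | [Br-].CC(C)(C)[Si](C)(C)OCCC[P+](c1ccccc1)(c1ccccc1)c1ccccc1 | intermediate
10 | [3-(tert-butyldimethylsilyloxy)propylidene]triphenylphosphorane | CC(C)(C)[Si](C)(C)OCCC=P(c1ccccc1)(c1ccccc1)c1ccccc1 | intermediate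
11 | (3Z,7E,11E)-1-(tert-butyldimethylsilyloxy)-4-[(tert-butyldiphenylsilyloxy)methyl]-8,12,16-trimethylheptadeca-3,7,11,15-tetraene | CC(C)(C)[Si](C)(C)OCC/C=C(\CO[Si](c1ccccc1)(c1ccccc1)C(C)(C)C)CC/C=C(\C)CC/C=C(\C)CCC=C(C)C | intermediate
12 | (3Z,7E,11E)-4-[(tert-butyldiphenylsilyloxy)methyl]-8,12,16-trimethylheptadeca-3,7,11,15-tetraen-1-ol | OCC/C=C(\CO[Si](c1ccccc1)(c1ccccc1)C(C)(C)C)CC/C=C(\C)CC/C=C(\C)CCC=C(C)C | intermediate
13 | (3Z,7E,11E)-4-[(tert-butyldiphenylsilyloxy)methyl]-8,12,16-trimethylheptadeca-3,7,11,15-tetraenal | O=CC/C=C(\CO[Si](c1ccccc1)(c1ccccc1)C(C)(C)C)CC/C=C(\C)CC/C=C(\C)CCC=C(C)C | intermediate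
14 | methyl propiolate | C#CC(=O)OC | starting material
15 | [1-(methoxycarbonyl)vinyl]diisobutylaluminium | C=C(C(=O)OC)[Al](CC(C)C)CC(C)C | intermediate
16 | methyl (5Z,9E,13E)-6-[(tert-butyldiphenylsilyloxy)methyl]-3-hydroxy-10,14,18-trimethyl-2-methylenenonadeca-5,9,13,17-tetraenoate, racemic | C=C(C(=O)OC)C(O)C/C=C(\CO[Si](c1ccccc1)(c1ccccc1)C(C)(C)C)CC/C=C(\C)CC/C=C(\C)CCC=C(C)C | intermediate
17 | methyl (5Z,9E,13E)-3-(tert-butoxycarbonyloxy)-6-[(tert-butyldiphenylsilyloxy)methyl]-10,14,18-trimethyl-2-methylenenonadeca-5,9,13,17-tetraenoate, racemic | C=C(C(=O)OC)C(OC(=O)OC(C)(C)C)C/C=C(\CO[Si](c1ccccc1)(c1ccccc1)C(C)(C)C)CC/C=C(\C)CC/C=C(\C)CCC=C(C)C | intermediate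
18 | methyl (5Z,9E,13E)-3-(tert-butoxycarbonyloxy)-6-(hydroxymethyl)-10,14,18-trimethyl-2-methylenenonadeca-5,9,13,17-tetraenoate, racemic | C=C(C(=O)OC)C(OC(=O)OC(C)(C)C)C/C=C(\CO)CC/C=C(\C)CC/C=C(\C)CCC=C(C)C | intermediate
19 | allylammonium alkoxide: (DHQD)2PHAL quaternised at one quinuclidine nitrogen by the 2-(methoxycarbonyl)alk-2-enyl chain, with the C6 alkoxide as internal counter-ion (enoate geometry not defined) | COc1ccc2nccc([C@@H]([C@H]3C[C@@H]4CC[N+]3(CC(C(=O)OC)=CC/C=C(\C[O-])CC/C=C(\C)CC/C=C(\C)CCC=C(C)C)C[C@@H]4CC)Oc3nnc(O[C@H]([C@H]4C[C@@H]5CCN4C[C@@H]5CC)c4ccnc5ccc(OC)cc45)c4ccccc34)c2c1 | intermediate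
20 | methyl 2-[(2S)-5-[(3E,7E)-4,8,12-trimethyltrideca-3,7,11-trien-1-yl]-3,6-dihydro-2H-pyran-2-yl]prop-2-enoate | C=C(C(=O)OC)[C@@H]1CC=C(CC/C=C(\C)CC/C=C(\C)CCC=C(C)C)CO1 | intermediate
21 | lithium 2-[(2S)-5-[(3E,7E)-4,8,12-trimethyltrideca-3,7,11-trien-1-yl]-3,6-dihydro-2H-pyran-2-yl]prop-2-enoate | [Li+].C=C(C(=O)[O-])[C@@H]1CC=C(CC/C=C(\C)CC/C=C(\C)CCC=C(C)C)CO1 | intermediate
22 | 2-[(2S)-5-[(3E,7E)-4,8,12-trimethyltrideca-3,7,11-trien-1-yl]-3,6-dihydro-2H-pyran-2-yl]prop-2-enoic acid | C=C(C(=O)O)[C@@H]1CC=C(CC/C=C(\C)CC/C=C(\C)CCC=C(C)C)CO1 | target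

**Step count**
Total steps: 12.
Longest linear sequence: 11 steps (steps 1–3 and 5–12, from hydroxyacetone).

**Steps most likely to fail**

1. Step 11 (labelled step).
   - What may go wrong: the hindered amine may add too slowly to an alkyl-substituted carbonate. The ammonium intermediate may lose a C3 proton and eliminate instead of cyclising. One enantiomer of the carbonate may lag, so the process stalls as a kinetic resolution. Facial selectivity may be poor.
   - Fallback: it sets out from 18 and returns at 20 by changing the activation mode from an allylammonium salt to a π-allyl metal complex. This is a Tsuji–Trost allylic etherification with a zerovalent palladium source, Pd2(dba)3·CHCl3, and one enantiomer of N,N′-(cyclohexane-1,2-diyl)bis[2-(diphenylphosphino)benzamide] in CH2Cl2 or toluene.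
   - Basis: ionisation of both carbonate enantiomers, fast π–σ–π interconversion of the diastereomeric complexes and attack of the tethered alcohol at the secondary terminus make up a dynamic kinetic asymmetric transformation. This is known for Morita–Baylis–Hillman carbonates with aliphatic alcohols, and ring size again enforces the branched regiochemistry.
   - This fallback makes no new compound (F0).

2. Step 8.
   - What may go wrong: the β,γ-alkene of the aldehyde may migrate into conjugation, the aldehyde may enolise, or residual hydride may reduce it while the mild vinylalane reacts.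
   - Fallback: it sets out from 13 and replaces the vinyl metal by an aldol–elimination sequence.
   - The lithium enolate of methyl 3-(dimethylamino)propanoate (LiN(iPr)2, THF, −78 °C) should add to 13 within minutes. This gives methyl (5Z,9E,13E)-6-[(tert-butyldiphenylsilyloxy)methyl]-2-[(dimethylamino)methyl]-3-hydroxy-10,14,18-trimethylnonadeca-5,9,13,17-tetraenoate F1.
   - MeI in acetone quaternises the amine to the trimethylammonium iodide F2.
   - K2CO3 at rt triggers E1cB loss of trimethylamine and creates the exo-methylene group, returning to the route at 16.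

3. Step 3.
   - What may go wrong: deprotonation may occur at the oxygen-bearing α-carbon, the hydrazone may alkylate twice, or hydrolysis may be incomplete.
   - Fallback: it sets out from 4 and builds the ketone from the acyl side, so no regiochemical choice exists.
   - The lithium enolate of N-methoxy-N-methylacetamide is alkylated with 4 to (4E,8E)-N-methoxy-N,5,9,13-tetramethyltetradeca-4,8,12-trienamide F3.
   - Chloromethyllithium (ClCH2I, MeLi·LiBr, −78 °C) converts it to (5E,9E)-1-chloro-6,10,14-trimethylpentadeca-5,9,13-trien-2-one F4.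
   - CsOAc in DMF gives (5E,9E)-6,10,14-trimethyl-2-oxopentadeca-5,9,13-trien-1-yl acetate F5.
   - K2CO3 in MeOH gives (5E,9E)-1-hydroxy-6,10,14-trimethylpentadeca-5,9,13-trien-2-one F6.
   - TBDPSCl with imidazole then returns to the route at 7.

**Further compounds**
F0 | step 11 | none | none
F1 | step 8 | methyl (5Z,9E,13E)-6-[(tert-butyldiphenylsilyloxy)methyl]-2-[(dimethylamino)methyl]-3-hydroxy-10,14,18-trimethylnonadeca-5,9,13,17-tetraenoate (diastereomer mixture) | CN(C)CC(C(=O)OC)C(O)C/C=C(\CO[Si](c1ccccc1)(c1ccccc1)C(C)(C)C)CC/C=C(\C)CC/C=C(\C)CCC=C(C)C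
F2 | step 8 | trimethylammonium iodide of F1 | [I-].C[N+](C)(C)CC(C(=O)OC)C(O)C/C=C(\CO[Si](c1ccccc1)(c1ccccc1)C(C)(C)C)CC/C=C(\C)CC/C=C(\C)CCC=C(C)C
F3 | step 3 | (4E,8E)-N-methoxy-N,5,9,13-tetramethyltetradeca-4,8,12-trienamide | CON(C)C(=O)CC/C=C(\C)CC/C=C(\C)CCC=C(C)C
F4 | step 3 | (5E,9E)-1-chloro-6,10,14-trimethylpentadeca-5,9,13-trien-2-one | ClCC(=O)CC/C=C(\C)CC/C=C(\C)CCC=C(C)C
F5 | step 3 | (5E,9E)-6,10,14-trimethyl-2-oxopentadeca-5,9,13-trien-1-yl acetate | CC(=O)OCC(=O)CC/C=C(\C)CC/C=C(\C)CCC=C(C)C
F6 | step 3 | (5E,9E)-1-hydroxy-6,10,14-trimethylpentadeca-5,9,13-trien-2-one | OCC(=O)CC/C=C(\C)CC/C=C(\C)CCC=C(C)C
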